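(The constants used here are invented, and the outcome is calculated.)

The pitfall is to read 2 mol% of precatalyst as working catalyst: it comes free with a half-life of 8.71 h, and the impurity stands against it at 0.700% of the charge.

    substrate + free catalyst ⇌ catalyst intermediate A (K1 = 3.46 /M, k1 = 315 /M/h)
    catalyst intermediate A → catalyst intermediate B (k2 = 486 /h)
    catalyst intermediate B → free catalyst + target (k3 = 53.3 /h)
    free catalyst + impurity → spent catalyst (k4 = 94700 /M/h)
    precatalyst → free catalyst (k5 = 0.0796 /h)

in all of them: precatalyst 2 mol%; impurity 1.4 mM
- cedar: substrate 0.20 M; time 20 h; everything together in a closed stirred flask, run for 20 h
- maple: substrate 0.20 M; a single well-mixed tank run continuously and read at steady state, 20 h in it on average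
- elm: substrate 0.20 M (fed, over 16.0 h); time 20 h; a stirred flask in which substrate is dosed at a steady rate over 16.0 h without added volume, worked up at 20 h
- larch: substrate 0.20 M; one stirred flow tank at steady state, fed with the mixture as stated, mean residence time 100 h

- the set-up with the highest amount of target at the outlet or at the end, in percent of the substrate put in ("none" if the first two lie within 2 percentage points) (cedar / maple / elm / larch / none)
- amount of target at the outlet or at the end, in percent of the substrate put in, cedar
- amount of target at the outlet or at the end, in percent of the substrate put in, maple
- amount of target at the outlet or at the end, in percent of the substrate put in, elm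
- amount of target at the outlet or at the end, in percent of the substrate put in, larch

I counted in fractions of the charge. One turnover of catalyst (the turnover time) costs a fixed 0.0208 h in the two forward steps, plus a capture time of 0.0188 h at full charge, which grows as the substrate fraction falls. Adding these up as substrate is used, leaving a given fraction in a batch costs the capture time times the natural log of one over that fraction, plus the fixed time times the fraction consumed.

Against that demand I set the supply in cedar. Ignoring the impurity gave 0.200 h, a ceiling of >99.9%. Charging the impurity for the whole run gave 0.0599 h, a floor of 89.0%. But released catalyst first matches the impurity at 5.41 h, and counting from there left 0.0775 h of catalyst-hours, live catalyst as a fraction of the charge summed over the hours. So I committed to 95.3% for cedar.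

In a tank, turnover runs at the outlet substrate, so the catalyst-hours equal the fraction consumed times the turnover time there. Larch holds 1.08 h, which gave me 98.2%, more than cedar.

The forecast named larch, with 95.3% for cedar (93.5% to 97%, inside my bracket ), 82.4% for maple, 92.7% for elm and 98.2% for larch, holding that “the 100 h tank gets the most catalyst time”.

The run gave 95.4% in cedar, 82.4% in maple, 92.4% in elm and 98.2% in larch, so larch came first. Cedar ended with 4.60% of its substrate standing, and leaving that much costs 0.0777 h of catalyst-hours, level with the 0.0775 h counted. Maple holds 0.106 h at steady state, and the tank rule turns its standing 17.5% of substrate into a need of 0.106 h.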